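The upper-unit pyran ring is closed at C3–C4 by an amine-catalysed domino reaction. C4 already carries ring A (C4a) and ring D (C8 of the lower unit) as a 2-hydroxybenzhydrol; its cation, stabilised by two phloroglucinol-type rings, is the electrophile. The C8a–OH adds to the iminium ion of a cinnamaldehyde (O1–C2, catalyst-set), and the resulting enamine carbon C3 then captures C4, closing the ring and fixing C2 and C4 (C3 transiently) in one operation. The formyl carbon that made C3 nucleophilic is excised to the 3-ketone, and hydride delivery opposite both aryl groups gives the all-cis 3-ol.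

Key step: step 8

Remark: the structure is read as an upper unit (2S,3S,4R) with the C2 aryl, C3–OH and C4 aryl groups all cis, joined through C4 to C8 of a (2R,3R,4S)-flavan-3,4-diol lower unit (2,3-cis-3,4-trans, i.e. epicatechin-4β-ol). Flavan numbering is used (upper unit rings A, C, B; lower unit rings D, F, E). Bn = benzyl, TBS = tert-butyldimethylsilyl.

Step 1
Reactants: 1 (−)-epicatechin
Product: 2 5,7,3',4'-tetra-O-benzyl-(−)-epicatechin
Conditions: BnBr (4.4 equiv), K2CO3, DMF, 0 °C → rt, N2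
Reagents that add atoms: benzyl bromide, BrCc1ccccc1
Why: Williamson etherification in which K2CO3 deprotonates only the four phenols (not the secondary 3-OH) and is too mild to disturb C2 or C3.

Step 2
Reactants: 2 5,7,3',4'-tetra-O-benzyl-(−)-epicatechin
Product: 3 5,7,3',4'-tetra-O-benzylepicatechin-4β-ol
Conditions: DDQ (1.5 equiv), CH2Cl2/H2O (20:1), 0 °C → rt
Reagents that add atoms: water, O
Why: Benzylic oxidation by DDQ (hydride abstraction at C4, activated by the ring-D ethers) gives a C4 cation that water should capture anti to the axial 3-OH, so the new centre is 4β (3,4-trans, 4S).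

Step 3
Reactants: 3 5,7,3',4'-tetra-O-benzylepicatechin-4β-ol
Product: 4 3,4-bis-O-TBS-5,7,3',4'-tetra-O-benzylepicatechin-4β-ol
Conditions: TBSOTf (3 equiv), 2,6-lutidine (5 equiv), CH2Cl2, −78 → 0 °C
Reagents that add atoms: tert-butyldimethylsilyl triflate, CC(C)(C)[Si](C)(C)OS(=O)(=O)C(F)(F)F
Why: Silyl ether formation with a silyl triflate and a hindered base masks the axial 3-OH and the ionisable benzylic 4-OH without free acid.

Step 4
Reactants: 4 3,4-bis-O-TBS-5,7,3',4'-tetra-O-benzylepicatechin-4β-ol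
Product: 5 8-bromo-3,4-bis-O-TBS-5,7,3',4'-tetra-O-benzylepicatechin-4β-ol
Conditions: NBS (1.05 equiv), CH2Cl2, −78 °C → 0 °C, dark
Reagents that add atoms: N-bromosuccinimide, O=C1CCC(=O)N1Br
Why: Electrophilic aromatic bromination, in which C8 is the more reactive of the two free ring-D positions of benzylated flavan-3-ols, should give the 8-bromide regioselectively.

Step 5
Reactants: 6 3,5-bis(benzyloxy)phenol
Product: 7 2,4-bis(benzyloxy)-6-hydroxybenzaldehyde
Conditions: MgCl2, Et3N, (CH2O)n, MeCN, reflux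
Reagents that add atoms: formaldehyde (as paraformaldehyde), C=O
Why: Magnesium-phenoxide-directed ortho-formylation, in which the phenoxide adds to formaldehyde at the ortho carbon and the hydroxymethyl intermediate is oxidised by a second formaldehyde through hydride transfer; the two ortho positions are equivalent.

Step 6
Reactants: 8 3,4-bis(benzyloxy)benzaldehyde
Product: 9 (E)-3-[3,4-bis(benzyloxy)phenyl]prop-2-enal
Conditions: Ph3P=CHCHO (1.1 equiv), toluene, 80 °C
Reagents that add atoms: (triphenylphosphoranylidene)acetaldehyde, O=CC=P(c1ccccc1)(c1ccccc1)c1ccccc1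
Why: Wittig olefination with the stabilised formylmethylene ylide should give the (E)-enal selectively.

Step 7
Reactants: 5 8-bromo-3,4-bis-O-TBS-5,7,3',4'-tetra-O-benzylepicatechin-4β-ol, 7 2,4-bis(benzyloxy)-6-hydroxybenzaldehyde
Product: 11 [2,4-bis(benzyloxy)-6-hydroxyphenyl](3,4-bis-O-TBS-5,7,3',4'-tetra-O-benzylepicatechin-4β-ol-8-yl)methanol (mixture of carbinol epimers), via aryllithium 10 (not isolated)
Conditions: 5, t-BuLi (2.1 equiv), THF, −78 °C; then sodium phenoxide of 7 (NaH, 1.0 equiv, THF), −78 → 0 °C; pH 7 buffer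
Reagents that add atoms: none
Why: Bromine–lithium exchange (faster than benzylic metalation at −78 °C) followed by 1,2-addition of the aryllithium to the formyl group of the pre-formed phenoxide forges the C4–C8 interflavan bond; the carbinol configuration is irrelevant because this centre is ionised in step 8.

Step 8
Reactants: 11 [2,4-bis(benzyloxy)-6-hydroxyphenyl](3,4-bis-O-TBS-5,7,3',4'-tetra-O-benzylepicatechin-4β-ol-8-yl)methanol, 9 (E)-3-[3,4-bis(benzyloxy)phenyl]prop-2-enal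
Product: 14 (2R,3R,4R)-5,7-bis(benzyloxy)-2-[3,4-bis(benzyloxy)phenyl]-4-(3,4-bis-O-TBS-5,7,3',4'-tetra-O-benzylepicatechin-4β-ol-8-yl)chromane-3-carbaldehyde (2,3-trans-3,4-trans; C2 and C4 aryl groups cis), via oxa-Michael enamine 12 (not isolated), via benzhydrylium enamine 13 (not isolated)
Conditions: (R)-2-[diphenyl(trimethylsilyloxy)methyl]pyrrolidine (20 mol%), 2-nitrobenzoic acid (20 mol%), toluene, rt
Reagents that add atoms: none
Why: The amine condenses with 9 to an (E)-iminium ion and the C8a–OH of 11 adds reversibly to its β-carbon from the face left open by the diphenyl(silyloxy)methyl group, giving enamine 12 with C2 set by the catalyst; the carboxylic acid then ionises the benzhydrol to cation 13, stabilised by the 2,4,6-trioxygenated rings A and D, and the enamine carbon C3 attacks C4 before hydrolysis releases 14 and the catalyst. The closest known reaction types are the aminocatalytic oxa-Michael/aldol and oxa-Michael/Michael domino syntheses of chromans (including 1,6-additions to ortho-hydroxyphenyl para-quinone methides) and the enamine SN1 alkylation of aldehydes with benzhydrols. The six-membered ring closes in the 6-(enolexo) mode at the enamine, exo-trig at C4 in the ring-D quinone-methide form of the cation and endo-trig in the ring-A form, both allowed. C2 is controlled by the catalyst (the usual steric-shielding model predicts that the (R)-catalyst gives the C2 configuration that is 2S in the target; the enantiomeric catalyst is equally available should the sense be opposite), whereas C4 and C3 should follow from a chair-like transition state with the C2 aryl group, the enamine methine and ring D pseudo-equatorial, i.e. 2,3-trans-3,4-trans with both aryl groups cis. C3 is epimerisable and is erased in step 9. The step needs O- over C-alkylation of the phenol and ionisation of the upper carbinol only: the reversible O-adduct is drained by intramolecular cation capture, and only the doubly benzylic carbinol, not the lower-unit C4 silyl ether, should ionise under a carboxylic acid.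

Step 9
Reactants: 14 (2R,3R,4R)-5,7-bis(benzyloxy)-2-[3,4-bis(benzyloxy)phenyl]-4-(lower-unit-8-yl)chromane-3-carbaldehyde
Product: 16 (2S,4R)-5,7-bis(benzyloxy)-2-[3,4-bis(benzyloxy)phenyl]-4-(3,4-bis-O-TBS-5,7,3',4'-tetra-O-benzylepicatechin-4β-ol-8-yl)chroman-3-one, via piperidine enamine 15 (not isolated)
Conditions: piperidine (1.2 equiv), 4 Å MS, toluene, rt; then O2, tetraphenylporphyrin (cat.), hν (visible), CH2Cl2, −78 °C
Reagents that add atoms: dioxygen, O=O
Why: Enamine formation at the α-branched aldehyde and [2+2] addition of singlet oxygen give a dioxetane that cleaves to the C3 ketone and N-formylpiperidine (oxidative deformylation) under neutral, cold conditions meant to leave C2 and C4 untouched.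

Step 10
Reactants: 16 (2S,4R)-4-(lower-unit-8-yl)-5,7,3',4'-tetra-O-benzylflavan-3-one
Product: 17 (2S,3S,4R)-5,7,3',4'-tetra-O-benzyl-4-(3,4-bis-O-TBS-5,7,3',4'-tetra-O-benzylepicatechin-4β-ol-8-yl)flavan-3-ol (all-cis)
Conditions: LiBH(s-Bu)3 (L-Selectride), LiBr, THF, −78 °C; then H2O
Reagents that add atoms: none
Why: Ketone reduction in which the bulky borohydride should attack the C3 carbonyl from the face opposite the two cis aryl groups at C2 and C4, so that the new C3–OH is cis to both (2,3-cis-3,4-cis), the same oxidation–reduction logic that turns catechin-type into epicatechin-type flavan-3-ols.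

Step 11
Reactants: 17 all-cis octa-O-benzyl bis-O-TBS dimer
Product: 18 3,4-bis-O-TBS ether (lower unit) of the target
Conditions: H2 (1 atm), Pd(OH)2/C, THF/EtOAc, rt
Reagents that add atoms: none
Why: Hydrogenolysis of the eight aryl benzyl ethers under neutral, non-protic conditions; the bulky silyl ether is kept on to shield the benzylic C4–O bond of the lower unit from hydrogenolysis, and the interflavan bond is inert.

Step 12
Reactants: 18 3,4-bis-O-TBS ether (lower unit) of the target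
Product: 19 target CNP0114173.1
Conditions: TBAF/AcOH (1:1), THF, 0 °C → rt, Ar
Reagents that add atoms: none
Why: Fluoride-mediated desilylation buffered with acetic acid frees the lower-unit 3- and 4-OH groups without the acid that would ionise the C4–OH or the free base that would promote oxidation of the polyphenol.

Compound list

1 | (−)-epicatechin | Oc1cc(O)c2c(c1)O[C@H](c1ccc(O)c(O)c1)[C@H](O)C2 | starting material
2 | 5,7,3',4'-tetra-O-benzyl-(−)-epicatechin | O(Cc1ccccc1)c1cc(OCc2ccccc2)c2c(c1)O[C@H](c1ccc(OCc3ccccc3)c(OCc3ccccc3)c1)[C@H](O)C2 | intermediate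
3 | 5,7,3',4'-tetra-O-benzylepicatechin-4β-ol (2,3-cis-3,4-trans flavan-3,4-diol) | O(Cc1ccccc1)c1cc(OCc2ccccc2)c2c(c1)O[C@H](c1ccc(OCc3ccccc3)c(OCc3ccccc3)c1)[C@H](O)[C@H]2O | intermediate
4 | 3,4-bis-O-TBS ether of 3 | c1c(OCc3ccccc3)cc(OCc3ccccc3)c2c1O[C@H](c1ccc(OCc3ccccc3)c(OCc3ccccc3)c1)[C@H](O[Si](C)(C)C(C)(C)C)[C@H]2O[Si](C)(C)C(C)(C)C | intermediate
5 | 8-bromo derivative of 4 | Brc1c(OCc3ccccc3)cc(OCc3ccccc3)c2c1O[C@H](c1ccc(OCc3ccccc3)c(OCc3ccccc3)c1)[C@H](O[Si](C)(C)C(C)(C)C)[C@H]2O[Si](C)(C)C(C)(C)C | intermediate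
6 | 3,5-bis(benzyloxy)phenol | Oc1cc(OCc2ccccc2)cc(OCc2ccccc2)c1 | starting material
7 | 2,4-bis(benzyloxy)-6-hydroxybenzaldehyde | O=Cc1c(O)cc(OCc2ccccc2)cc1OCc1ccccc1 | intermediate
8 | 3,4-bis(benzyloxy)benzaldehyde | O=Cc1ccc(OCc2ccccc2)c(OCc2ccccc2)c1 | starting material
9 | (E)-3-[3,4-bis(benzyloxy)phenyl]prop-2-enal | O=C/C=C/c1ccc(OCc2ccccc2)c(OCc2ccccc2)c1 | intermediate
10 | 8-lithio derivative of 4 (not isolated) | [Li]c1c(OCc3ccccc3)cc(OCc3ccccc3)c2c1O[C@H](c1ccc(OCc3ccccc3)c(OCc3ccccc3)c1)[C@H](O[Si](C)(C)C(C)(C)C)[C@H]2O[Si](C)(C)C(C)(C)C | intermediate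
11 | 2-hydroxybenzhydrol joining ring A to C8 of the lower unit (carbinol epimers) | Oc1cc(OCc2ccccc2)cc(OCc2ccccc2)c1C(O)c1c(OCc3ccccc3)cc(OCc3ccccc3)c2c1O[C@H](c1ccc(OCc3ccccc3)c(OCc3ccccc3)c1)[C@H](O[Si](C)(C)C(C)(C)C)[C@H]2O[Si](C)(C)C(C)(C)C | intermediate
12 | O1–C2 ether (C2 set) carrying the (E)-enamine of the catalyst, benzhydrol intact (not isolated) | c1ccccc1COc1cc(OCc2ccccc2)c(C(O)c4c(OCc6ccccc6)cc(OCc6ccccc6)c5c4O[C@H](c4ccc(OCc6ccccc6)c(OCc6ccccc6)c4)[C@H](O[Si](C)(C)C(C)(C)C)[C@H]5O[Si](C)(C)C(C)(C)C)c(c1)O[C@@H](c1ccc(OCc2ccccc2)c(OCc2ccccc2)c1)/C=C/N1CCC[C@@H]1C(c1ccccc1)(c1ccccc1)O[Si](C)(C)C | intermediate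
13 | benzhydrylium ion of 12 (2-nitrobenzoate counter-ion; not isolated) | c1ccccc1COc1cc(OCc2ccccc2)c([CH+]c4c(OCc6ccccc6)cc(OCc6ccccc6)c5c4O[C@H](c4ccc(OCc6ccccc6)c(OCc6ccccc6)c4)[C@H](O[Si](C)(C)C(C)(C)C)[C@H]5O[Si](C)(C)C(C)(C)C)c(c1)O[C@@H](c1ccc(OCc2ccccc2)c(OCc2ccccc2)c1)/C=C/N1CCC[C@@H]1C(c1ccccc1)(c1ccccc1)O[Si](C)(C)C | intermediate
14 | (2R,3R,4R)-3-formyl-4-arylflavan (2,3-trans-3,4-trans; C2 and C4 aryl groups cis) | O(Cc1ccccc1)c1cc(OCc2ccccc2)c2c(c1)O[C@@H](c1ccc(OCc3ccccc3)c(OCc3ccccc3)c1)[C@H](C=O)[C@H]2c1c(OCc3ccccc3)cc(OCc3ccccc3)c2c1O[C@H](c1ccc(OCc3ccccc3)c(OCc3ccccc3)c1)[C@H](O[Si](C)(C)C(C)(C)C)[C@H]2O[Si](C)(C)C(C)(C)C | intermediate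
15 | piperidine enamine of 14 (C3=CH–N, double-bond geometry not controlled; C2 and C4 as in 14; not isolated) | O(Cc1ccccc1)c1cc(OCc2ccccc2)c2c(c1)O[C@@H](c1ccc(OCc3ccccc3)c(OCc3ccccc3)c1)C(=CN1CCCCC1)[C@H]2c1c(OCc3ccccc3)cc(OCc3ccccc3)c2c1O[C@H](c1ccc(OCc3ccccc3)c(OCc3ccccc3)c1)[C@H](O[Si](C)(C)C(C)(C)C)[C@H]2O[Si](C)(C)C(C)(C)C | intermediate
16 | (2S,4R)-4-arylflavan-3-one (aryl groups cis) | O(Cc1ccccc1)c1cc(OCc2ccccc2)c2c(c1)O[C@@H](c1ccc(OCc3ccccc3)c(OCc3ccccc3)c1)C(=O)[C@H]2c1c(OCc3ccccc3)cc(OCc3ccccc3)c2c1O[C@H](c1ccc(OCc3ccccc3)c(OCc3ccccc3)c1)[C@H](O[Si](C)(C)C(C)(C)C)[C@H]2O[Si](C)(C)C(C)(C)C | intermediate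
17 | (2S,3S,4R) all-cis 4-arylflavan-3-ol, octa-O-benzyl, lower-unit 3,4-bis-O-TBS | O(Cc1ccccc1)c1cc(OCc2ccccc2)c2c(c1)O[C@@H](c1ccc(OCc3ccccc3)c(OCc3ccccc3)c1)[C@@H](O)[C@H]2c1c(OCc3ccccc3)cc(OCc3ccccc3)c2c1O[C@H](c1ccc(OCc3ccccc3)c(OCc3ccccc3)c1)[C@H](O[Si](C)(C)C(C)(C)C)[C@H]2O[Si](C)(C)C(C)(C)C | intermediate
18 | target with the lower-unit 3- and 4-OH as TBS ethers | Oc1cc(O)c2c(c1)O[C@@H](c1ccc(O)c(O)c1)[C@@H](O)[C@H]2c1c(O)cc(O)c2c1O[C@H](c1ccc(O)c(O)c1)[C@H](O[Si](C)(C)C(C)(C)C)[C@H]2O[Si](C)(C)C(C)(C)C | intermediate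
19 | CNP0114173.1 | Oc1cc(O)c2c(c1)O[C@@H](c1ccc(O)c(O)c1)[C@@H](O)[C@H]2c1c(O)cc(O)c2c1O[C@H](c1ccc(O)c(O)c1)[C@H](O)[C@H]2O | target

Total step count: 12. Longest linear sequence: 10 steps (1 → 2 → 3 → 4 → 5 → 11 → 14 → 16 → 17 → 18 → 19).

Steps most likely to fail

Step 8. The iminium ion may alkylate the electron-rich ring A at carbon instead of oxygen, or the ring closure may show poor facial selectivity at C4. The fallback closes the same C3–C4 bond by metathesis and sets C4 by hydroboration; it sets out from 7, 9 and bromide 5 (as aryllithium 10) and returns at ketone 16. Enal 9 is reduced (NaBH4, CeCl3·7H2O, MeOH) to (E)-3-[3,4-bis(benzyloxy)phenyl]prop-2-en-1-ol F1, which is converted (ClCO2Me, pyridine) into its methyl carbonate F2. Iridium-catalysed asymmetric allylic etherification of the lithium phenoxide of 7 with F2 ([Ir(cod)Cl]2, chiral BINOL-derived phosphoramidite ligand, THF, 50 °C) should give the branched (R)-1-arylallyl aryl ether aldehyde F3 with C2 set. Aryllithium 10 adds to F3 to give the diarylcarbinol F4, Dess–Martin oxidation gives the diaryl ketone F5, and methylenation (Cp2TiMe2, toluene, 70 °C) gives the 1,1-diarylethylene F6. Ring-closing metathesis (second-generation Hoveyda–Grubbs catalyst, toluene, 80 °C) should give the 4-aryl-2H-chromene F7. Hydroboration–oxidation (BH3·SMe2; NaBO3·4H2O) from the face opposite the C2 aryl group places boron at C3 and hydrogen at C4, giving the 2,3-trans-3,4-trans alcohol F8 with both aryl groups cis, and Dess–Martin oxidation of F8 gives 16.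

Step 9. The β-aryloxy enamine may open by retro-oxa-Michael reaction and scramble C2, or enamine formation at the hindered aldehyde may stall. The fallback avoids any enamine or enolate at C3; it sets out from 14 and returns at 16. Pinnick oxidation (NaClO2, NaH2PO4, 2-methyl-2-butene, t-BuOH/H2O) gives the carboxylic acid F9, which is coupled with 2-mercaptopyridine N-oxide (DCC) to the Barton ester F10. Barton decarboxylative hydroxylation (O2, t-BuSH, hν; then P(OMe)3) gives the nor-alcohol F11 as C3 epimers, and Dess–Martin oxidation of F11 gives 16.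

Step 7. Addition of the hindered aryllithium to the deactivated, doubly ortho-substituted phenoxide aldehyde may be slow, with proton transfer from benzyl ether positions competing. The fallback reverses the roles of the partners; it sets out from 10 and 6 and returns at 11. Aryllithium 10 is quenched with DMF to give the lower-unit 8-carbaldehyde F12, and the bromomagnesium phenoxide of 6 (EtMgBr, toluene) undergoes magnesium-directed ortho-hydroxyalkylation with F12 to give 11.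

Further compounds

F1 | step 8 | (E)-3-[3,4-bis(benzyloxy)phenyl]prop-2-en-1-ol | OC/C=C/c1ccc(OCc2ccccc2)c(OCc2ccccc2)c1
F2 | step 8 | (E)-3-[3,4-bis(benzyloxy)phenyl]allyl methyl carbonate | COC(=O)OC/C=C/c1ccc(OCc2ccccc2)c(OCc2ccccc2)c1
F3 | step 8 | 2-{[(1R)-1-[3,4-bis(benzyloxy)phenyl]prop-2-en-1-yl]oxy}-4,6-bis(benzyloxy)benzaldehyde | O=Cc1c(OCc2ccccc2)cc(OCc2ccccc2)cc1O[C@@H](c1ccc(OCc2ccccc2)c(OCc2ccccc2)c1)C=C
F4 | step 8 | diarylcarbinol from 10 and F3 (carbinol epimers) | OC(c1c(OCc2ccccc2)cc(OCc2ccccc2)cc1O[C@@H](c1ccc(OCc2ccccc2)c(OCc2ccccc2)c1)C=C)c1c(OCc3ccccc3)cc(OCc3ccccc3)c2c1O[C@H](c1ccc(OCc3ccccc3)c(OCc3ccccc3)c1)[C@H](O[Si](C)(C)C(C)(C)C)[C@H]2O[Si](C)(C)C(C)(C)C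
F5 | step 8 | diaryl ketone from F4 | O=C(c1c(OCc2ccccc2)cc(OCc2ccccc2)cc1O[C@@H](c1ccc(OCc2ccccc2)c(OCc2ccccc2)c1)C=C)c1c(OCc3ccccc3)cc(OCc3ccccc3)c2c1O[C@H](c1ccc(OCc3ccccc3)c(OCc3ccccc3)c1)[C@H](O[Si](C)(C)C(C)(C)C)[C@H]2O[Si](C)(C)C(C)(C)C
F6 | step 8 | 1,1-diarylethylene diene from F5 | C=C(c1c(OCc2ccccc2)cc(OCc2ccccc2)cc1O[C@@H](c1ccc(OCc2ccccc2)c(OCc2ccccc2)c1)C=C)c1c(OCc3ccccc3)cc(OCc3ccccc3)c2c1O[C@H](c1ccc(OCc3ccccc3)c(OCc3ccccc3)c1)[C@H](O[Si](C)(C)C(C)(C)C)[C@H]2O[Si](C)(C)C(C)(C)C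
F7 | step 8 | 4-(lower-unit-8-yl)-5,7,3',4'-tetra-O-benzyl-2H-chromene (flav-3-ene), C2 as in the target | O(Cc1ccccc1)c1cc(OCc2ccccc2)c2c(c1)O[C@@H](c1ccc(OCc3ccccc3)c(OCc3ccccc3)c1)C=C2c1c(OCc3ccccc3)cc(OCc3ccccc3)c2c1O[C@H](c1ccc(OCc3ccccc3)c(OCc3ccccc3)c1)[C@H](O[Si](C)(C)C(C)(C)C)[C@H]2O[Si](C)(C)C(C)(C)C
F8 | step 8 | 2,3-trans-3,4-trans 4-arylflavan-3-ol (C3 epimer of 17) | O(Cc1ccccc1)c1cc(OCc2ccccc2)c2c(c1)O[C@@H](c1ccc(OCc3ccccc3)c(OCc3ccccc3)c1)[C@H](O)[C@H]2c1c(OCc3ccccc3)cc(OCc3ccccc3)c2c1O[C@H](c1ccc(OCc3ccccc3)c(OCc3ccccc3)c1)[C@H](O[Si](C)(C)C(C)(C)C)[C@H]2O[Si](C)(C)C(C)(C)C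
F9 | step 9 | flavan-3-carboxylic acid from 14 | O(Cc1ccccc1)c1cc(OCc2ccccc2)c2c(c1)O[C@@H](c1ccc(OCc3ccccc3)c(OCc3ccccc3)c1)[C@H](C(=O)O)[C@H]2c1c(OCc3ccccc3)cc(OCc3ccccc3)c2c1O[C@H](c1ccc(OCc3ccccc3)c(OCc3ccccc3)c1)[C@H](O[Si](C)(C)C(C)(C)C)[C@H]2O[Si](C)(C)C(C)(C)C
F10 | step 9 | Barton ester (2-thioxopyridin-1-yl ester) of F9 | O(Cc1ccccc1)c1cc(OCc2ccccc2)c2c(c1)O[C@@H](c1ccc(OCc3ccccc3)c(OCc3ccccc3)c1)[C@H](C(=O)On1ccccc1=S)[C@H]2c1c(OCc3ccccc3)cc(OCc3ccccc3)c2c1O[C@H](c1ccc(OCc3ccccc3)c(OCc3ccccc3)c1)[C@H](O[Si](C)(C)C(C)(C)C)[C@H]2O[Si](C)(C)C(C)(C)C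
F11 | step 9 | 4-arylflavan-3-ol as a mixture of C3 epimers | O(Cc1ccccc1)c1cc(OCc2ccccc2)c2c(c1)O[C@@H](c1ccc(OCc3ccccc3)c(OCc3ccccc3)c1)C(O)[C@H]2c1c(OCc3ccccc3)cc(OCc3ccccc3)c2c1O[C@H](c1ccc(OCc3ccccc3)c(OCc3ccccc3)c1)[C@H](O[Si](C)(C)C(C)(C)C)[C@H]2O[Si](C)(C)C(C)(C)C
F12 | step 7 | 8-formyl derivative of 4 | O=Cc1c(OCc3ccccc3)cc(OCc3ccccc3)c2c1O[C@H](c1ccc(OCc3ccccc3)c(OCc3ccccc3)c1)[C@H](O[Si](C)(C)C(C)(C)C)[C@H]2O[Si](C)(C)C(C)(C)C
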